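**Plan** (lactone ring numbered C1 (C=O), O2, C3, C4, C4a–C8a; side chain C1'–C11', carbinol at C6')
1. Retrosynthetic cuts, in order: the 8-O–methyl ether and a C6' O-benzoate (helpers); then C5'–C6', which splits the molecule into a lactone carrying a C4'=C5' terminal alkene, hexanal (C6'–C11') and benzoyl bromide; then C1–C8a/C1–O2 (CO insertion); then C1'–C2' and C4–C4a (two Grignard openings at the two ends of epichlorohydrin).
2. Forward order: aryl–C4 bond, ring bromination at the future C8a, epoxide, C1'–C2' bond, carbonylative closure of the benzo-fused δ-lactone ring, four-component union of the chain, debenzoylation, 8-O-demethylation.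
3. Enabling feature: C6' is an isolated dialkyl carbinol flanked by two n-alkyl arms (C1'–C5' and C7'–C11') that no ketone reduction could tell apart, so its configuration is best set while the C5'–C6' bond is made.
4. C6' sits at the aldehyde oxidation level and C5' ends a tether that keeps the alkene four CH2 groups from the dihydroisocoumarin ring and C3, so an α-acyloxy radical at C6' and a primary alkyl–nickel at C5' can meet without interference.
5. Stereochemistry: C3 (R) comes from (S)-epichlorohydrin and is never touched after step 1; C6' (S) comes from the chiral Ni/bis(oxazoline) catalyst in the key step.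

Key step: step 6

Assumption: Grignard reagents 1 and 6 are bought as THF solutions, and the bis(oxazoline) enantiomer for step 6 is the one whose sense of induction leads to the (S)-ester, to be assigned on a hexanal/1-octene model before 8 is committed.

Step 1
Reactants: 1 3,5-dimethoxyphenylmagnesium chloride; 2 (S)-epichlorohydrin
Product: 3 (2S)-1-chloro-3-(3,5-dimethoxyphenyl)propan-2-ol
Conditions: CuI (10 mol%), THF, −40 → −10 °C; aq. NH4Cl
Reagents that add atoms: none
Why: Copper-catalysed Grignard opening of a terminal epoxide should occur by SN2 attack at the oxirane CH2 (not at C–Cl) with cold quench before the chloro-alkoxide can re-close, so the carbinol centre of 2 is carried over untouched.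

Step 2
Reactants: 3 (2S)-1-chloro-3-(3,5-dimethoxyphenyl)propan-2-ol
Product: 4 (2S)-1-(2-bromo-3,5-dimethoxyphenyl)-3-chloropropan-2-ol
Conditions: NBS (1.0 equiv), MeCN, 0 °C
Reagents that add atoms: N-bromosuccinimide, O=C1CCC(=O)N1Br
Why: Electrophilic aromatic bromination of the 3,5-dimethoxyalkylbenzene should go to the position ortho to the side chain and para to a methoxy group (the two such positions are equivalent) rather than to the position between the two methoxy groups, and it is run before any alkene is present.

Step 3
Reactants: 4 (2S)-1-(2-bromo-3,5-dimethoxyphenyl)-3-chloropropan-2-ol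
Product: 5 (2S)-2-[(2-bromo-3,5-dimethoxyphenyl)methyl]oxirane
Conditions: NaOH (2 M aq.), THF, 0 °C → rt
Reagents that add atoms: none
Why: Intramolecular Williamson etherification of the chlorohydrin (alkoxide displaces the primary chloride) should close the epoxide without touching the stereocentre.

Step 4
Reactants: 5 (2S)-2-[(2-bromo-3,5-dimethoxyphenyl)methyl]oxirane; 6 but-3-en-1-ylmagnesium bromide
Product: 7 (2R)-1-(2-bromo-3,5-dimethoxyphenyl)hept-6-en-2-ol
Conditions: CuI (10 mol%), THF, −40 → −20 °C; aq. NH4Cl
Reagents that add atoms: none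
Why: Copper-catalysed Grignard opening of the terminal epoxide at its CH2 should form the C1'–C2' bond while the electron-rich aryl bromide stays inert at low temperature; the C–O centre is retained, and the descriptor becomes R only through the change in CIP priorities.

Step 5
Reactants: 7 (2R)-1-(2-bromo-3,5-dimethoxyphenyl)hept-6-en-2-ol
Product: 8 (3R)-6,8-dimethoxy-3-(pent-4-en-1-yl)-3,4-dihydro-1H-isochromen-1-one
Conditions: Pd(OAc)2 (5 mol%), Xantphos (6 mol%), CO (1 atm), K2CO3, toluene, 100 °C
Reagents that add atoms: carbon monoxide, [C-]#[O+]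
Why: Palladium-catalysed carbonylative lactonisation (oxidative addition into C–Br, CO insertion, capture of the acyl-palladium by the tethered secondary alcohol in a 6-exo-trig acyl substitution) should build the δ-lactone ring with C3 untouched.

Step 6
Reactants: 8 (3R)-6,8-dimethoxy-3-(pent-4-en-1-yl)-3,4-dihydro-1H-isochromen-1-one; 9 hexanal; 10 benzoyl bromide
Product: 12 (6S)-1-[(3R)-6,8-dimethoxy-1-oxo-3,4-dihydro-1H-isochromen-3-yl]undecan-6-yl benzoate, via racemic 1-bromohexyl benzoate 11 (not isolated)
Conditions: 9 + 10 (1.5 equiv each), rt, 30 min; then 8, NiBr2·glyme (10 mol%), chiral bis(oxazoline) L* (12 mol%), (EtO)3SiH (2 equiv), K3PO4·H2O (2 equiv), THF/DMA, 0 °C → rt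
Reagents that add atoms: none
Why: Hexanal and benzoyl bromide should add to each other to give racemic α-bromoalkyl ester 11; a ligated Ni–H formed from Ni(II), the hydrosilane and phosphate adds across the C4'=C5' alkene of 8 with nickel at the terminal carbon, and the primary alkyl–nickel abstracts bromine from 11, recombines with the planar α-benzoyloxy radical and reductively eliminates the C5'–C6' bond. The closest known reaction type is the Ni/bis(oxazoline)-catalysed enantioconvergent four-component coupling of an aldehyde, an acyl bromide, a terminal olefin and a hydrosilane to esters of dialkyl carbinols, applied here to a functionalised olefin. No ring is closed. The new C6' centre should be set S by the chiral ligand alone, because both enantiomers of 11 pass through the same radical and the C3 centre lies six bonds away. The step needs linear (anti-Markovnikov) regioselectivity, which the unhindered monosubstituted alkene secures, and chemoselectivity for the C–Br bond over the lactone and aryl ethers, which the mild silane/phosphate conditions and the absence of any aryl halide in 8 secure. The benzoyl group serves as radical-stabilising and nickel-binding activator and as protecting group, and is removed in step 7.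

Step 7
Reactants: 12 (6S)-1-[(3R)-6,8-dimethoxy-1-oxo-3,4-dihydro-1H-isochromen-3-yl]undecan-6-yl benzoate
Product: 14 (3R)-3-[(6S)-6-hydroxyundecyl]-6,8-dimethoxy-3,4-dihydro-1H-isochromen-1-one, via ring-opened dihydroxy acid 13 (not isolated)
Conditions: LiOH·H2O (5 equiv), THF/MeOH/H2O, 40 °C; then 2 M HCl to pH 1, rt
Reagents that add atoms: lithium hydroxide, [Li+].[OH-] (its oxygen enters the carboxyl group of 13 and can remain as the carbonyl oxygen of 14)
Why: Ester saponification cleaves the benzoate at the acyl–oxygen bond so C6' keeps its S configuration, and the lactone that opens alongside should re-close on acidification through the C3 hydroxyl (six-membered lactonisation, C3–O bond never broken), the C6' hydroxyl being unable to compete because it would need a twelve-membered ring.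

Step 8
Reactants: 14 (3R)-3-[(6S)-6-hydroxyundecyl]-6,8-dimethoxy-3,4-dihydro-1H-isochromen-1-one
Product: 15 (3R)-8-hydroxy-3-[(6S)-6-hydroxyundecyl]-6-methoxy-3,4-dihydro-1H-isochromen-1-one (CNP0312787.1)
Conditions: BCl3 (1 M in CH2Cl2, 3 equiv), CH2Cl2, −78 → 0 °C; aq. NaHCO3
Reagents that add atoms: none
Why: Chelation-controlled Lewis-acid ether cleavage should remove only the 8-O-methyl group, because boron bridges the lactone carbonyl and the peri methoxy oxygen in a six-membered chelate while the 6-methoxy group has no such partner, and the C6' hydroxyl is expected to be held as a borate ester that is hydrolysed on work-up.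

**Compound list**
1 | 3,5-dimethoxyphenylmagnesium chloride (1.0 M in THF) | COc1cc(OC)cc([Mg]Cl)c1 | starting material
2 | (S)-epichlorohydrin, (2S)-2-(chloromethyl)oxirane | ClC[C@@H]1CO1 | starting material
3 | (2S)-1-chloro-3-(3,5-dimethoxyphenyl)propan-2-ol | ClC[C@@H](O)Cc1cc(OC)cc(OC)c1 | intermediate
4 | (2S)-1-(2-bromo-3,5-dimethoxyphenyl)-3-chloropropan-2-ol | ClC[C@@H](O)Cc1cc(OC)cc(OC)c1Br | intermediate
5 | (2S)-2-[(2-bromo-3,5-dimethoxyphenyl)methyl]oxirane | COc1cc(OC)c(Br)c(C[C@H]2CO2)c1 | intermediate
6 | but-3-en-1-ylmagnesium bromide (0.5 M in THF) | C=CCC[Mg]Br | starting material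
7 | (2R)-1-(2-bromo-3,5-dimethoxyphenyl)hept-6-en-2-ol | C=CCCC[C@@H](O)Cc1cc(OC)cc(OC)c1Br | intermediate
8 | (3R)-6,8-dimethoxy-3-(pent-4-en-1-yl)-3,4-dihydro-1H-isochromen-1-one | C=CCCC[C@@H]1Cc2cc(OC)cc(OC)c2C(=O)O1 | intermediate
9 | hexanal | CCCCCC=O | starting material
10 | benzoyl bromide | O=C(Br)c1ccccc1 | starting material
11 | racemic 1-bromohexyl benzoate (formed in the flask) | CCCCCC(Br)OC(=O)c1ccccc1 | intermediate
12 | (6S)-1-[(3R)-6,8-dimethoxy-1-oxo-3,4-dihydro-1H-isochromen-3-yl]undecan-6-yl benzoate | CCCCC[C@H](OC(=O)c1ccccc1)CCCCC[C@@H]1Cc2cc(OC)cc(OC)c2C(=O)O1 | intermediate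
13 | 2-[(2R,7S)-2,7-dihydroxydodecyl]-4,6-dimethoxybenzoic acid (formed in the flask as its lithium salt) | CCCCC[C@H](O)CCCCC[C@@H](O)Cc1cc(OC)cc(OC)c1C(=O)O | intermediate
14 | (3R)-3-[(6S)-6-hydroxyundecyl]-6,8-dimethoxy-3,4-dihydro-1H-isochromen-1-one | CCCCC[C@H](O)CCCCC[C@@H]1Cc2cc(OC)cc(OC)c2C(=O)O1 | intermediate
15 | (3R)-8-hydroxy-3-[(6S)-6-hydroxyundecyl]-6-methoxy-3,4-dihydro-1H-isochromen-1-one | CCCCC[C@H](O)CCCCC[C@@H]1Cc2cc(OC)cc(O)c2C(=O)O1 | target

**Totals**
Total step count: 8. Longest linear sequence: 8 steps (1 and 2 to 15).

**Steps most likely to fail**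

Step 6. The catalyst may fail to control the C6' configuration, the Ni–H may chain-walk and give branched isomers, or the bromo ester formed in the flask may be hydrolysed by the hydrated phosphate before it couples. The fallback sets out from 8 and joins the chain at C4'=C5' instead, with the carbinol centre bought. Olefin cross-metathesis of 8 with commercial (S)-oct-1-en-3-ol (CCCCC[C@H](O)C=C, 3 equiv; Hoveyda–Grubbs II 5 mol%, CH2Cl2, 40 °C) should give (3R)-3-[(4E,6S)-6-hydroxyundec-4-en-1-yl]-6,8-dimethoxy-3,4-dihydro-1H-isochromen-1-one F1. Hydrogenation of the alkene (H2 1 atm, PtO2, EtOAc) then returns to the route at 14, and step 7 is no longer needed.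

Step 5. Oxidative addition into the electron-rich, doubly ortho-flanked C–Br bond may be slow, and palladium hydrides may migrate the terminal alkene. The fallback sets out from 7 and installs the carboxyl carbon by organolithium chemistry. n-BuLi (2.2 equiv, THF, −78 °C) should deprotonate the alcohol and exchange the bromine to give lithium (2R)-1-(2-lithio-3,5-dimethoxyphenyl)hept-6-en-2-olate F2. Quenching with CO2 and then dilute HCl should give 2-[(2R)-2-hydroxyhept-6-en-1-yl]-4,6-dimethoxybenzoic acid F3. Catalytic TsOH in CH2Cl2 at rt should close this acid to the lactone, returning to the route at 8.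

Step 8. Regiocontrol of the ether cleavage may be lost (the 6-methoxy group also removed), or the unprotected C6' carbinol may react further with the Lewis acid by way of its borate. The fallback sets out from 12 and reverses the order of the two deprotections, so that the carbinol stays acylated during the Lewis-acid step. BCl3 (CH2Cl2, −78 → 0 °C) on 12 should give (6S)-1-[(3R)-8-hydroxy-6-methoxy-1-oxo-3,4-dihydro-1H-isochromen-3-yl]undecan-6-yl benzoate F4. LiOH (THF/MeOH/H2O, 40 °C) should then cleave the benzoate and open the lactone to 2-[(2R,7S)-2,7-dihydroxydodecyl]-6-hydroxy-4-methoxybenzoic acid F5, which is not isolated. Acidification with 2 M HCl at rt should re-close the lactone and arrive directly at the target 15.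

**Further compounds**
F1 | step 6 | (3R)-3-[(4E,6S)-6-hydroxyundec-4-en-1-yl]-6,8-dimethoxy-3,4-dihydro-1H-isochromen-1-one | CCCCC[C@H](O)/C=C/CCC[C@@H]1Cc2cc(OC)cc(OC)c2C(=O)O1
F2 | step 5 | lithium (2R)-1-(2-lithio-3,5-dimethoxyphenyl)hept-6-en-2-olate | C=CCCC[C@@H](O[Li])Cc1cc(OC)cc(OC)c1[Li]
F3 | step 5 | 2-[(2R)-2-hydroxyhept-6-en-1-yl]-4,6-dimethoxybenzoic acid | C=CCCC[C@@H](O)Cc1cc(OC)cc(OC)c1C(=O)O
F4 | step 8 | (6S)-1-[(3R)-8-hydroxy-6-methoxy-1-oxo-3,4-dihydro-1H-isochromen-3-yl]undecan-6-yl benzoate | CCCCC[C@H](OC(=O)c1ccccc1)CCCCC[C@@H]1Cc2cc(OC)cc(O)c2C(=O)O1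
F5 | step 8 | 2-[(2R,7S)-2,7-dihydroxydodecyl]-6-hydroxy-4-methoxybenzoic acid | CCCCC[C@H](O)CCCCC[C@@H](O)Cc1cc(OC)cc(O)c1C(=O)O
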